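Numbering: C1–C7 is the heptanoid chain (C1 benzylic CH2 at the chain aryl, C3 carbinol, C5=C6 alkene, C7 methine bearing ring B); ring A is C8–C13, with C8 bonded to C7, C9 (OH), C10 (H), C11 (OMe), C12 (bears the enone carbonyl) and C13 (OH); in the alkyne intermediates C8 and C9 are the alkyne carbons.
Retrosynthesis: the C12–acyl bond is cut first (aryllithium plus cinnamoyl Weinreb amide); ring A is then cut at C8–C13 and C9–C10 into 3-methoxycyclobut-2-en-1-one (C10–C13) and a silyl ynol ether (C8, C9) that already carries C7, ring B and the C1–C6 chain; the ynol ether is cut at C5=C6 (cross-metathesis) and at C7–C8 (allylic alkynylation).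
Enabling feature: C8, the ring A carbon bonded to C7, lies between the oxygenated carbons C9 and C13 and para to the methoxy carbon C11, the pattern produced when the two carbons of an ynol ether are inserted into a 3-methoxy vinylketene; once the C9 silyl group is removed, C10 and C12 are equivalent, so the enone has only one site to enter.
Forward: ring B carbinol → C7 enyne; C1–C4 aldehyde → homoallylic silyl ether; cross-metathesis joins them; the alkyne terminus is oxidised to the ynol ether; ring A (the only ring formed) is grown on C7; the 4-hydroxycinnamoyl unit is attached last and all protecting groups are removed in one acid step.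
Stereochemistry: C7 (S) from ligand-controlled iridium-catalysed allylic alkynylation of a racemic carbinol; C3 (S) from reagent-controlled Brown allylation; C5=C6 (E) from metathesis; enone (E) from Horner–Wadsworth–Emmons olefination; the ring-forming step creates no stereocentre.

Key step: step 13

Shorthand: Hp = (1S,2E,5S)-5-[(tert-butyldimethylsilyl)oxy]-1,7-bis[4-(methoxymethoxy)phenyl]hept-2-en-1-yl, attached through C7.
Assumption: the (S)-configured phosphoramidite–olefin ligand is taken to give the (S)-enyne 5 in step 3; if the sense of induction is the opposite, the enantiomeric ligand is used and nothing else changes.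

Step 1
Reactants: 1 4-hydroxybenzaldehyde
Product: 2 4-(methoxymethoxy)benzaldehyde
Conditions: MOMCl, i-Pr2NEt, CH2Cl2, 0 °C → rt
Reagents that add atoms: chloromethyl methyl ether (MOMCl), COCCl
Why: O-alkylation of the phenol by the reactive α-chloro ether gives the acetal-type MOM ether, which tolerates every basic, organometallic and thermal step that follows.

Step 2
Reactants: 2 4-(methoxymethoxy)benzaldehyde
Product: 3 rac-1-[4-(methoxymethoxy)phenyl]prop-2-en-1-ol
Conditions: CH2=CHMgBr, THF, 0 °C; then H2O/NH4Cl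
Reagents that add atoms: vinylmagnesium bromide, C=C[Mg]Br
Why: Grignard 1,2-addition to the aldehyde; the racemate is sufficient because the next step is enantioconvergent.

Step 3
Reactants: 3 rac-1-[4-(methoxymethoxy)phenyl]prop-2-en-1-ol; 4 potassium trifluoro[(trimethylsilyl)ethynyl]borate
Product: 5 trimethyl[(3S)-3-[4-(methoxymethoxy)phenyl]pent-4-en-1-yn-1-yl]silane
Conditions: [Ir(cod)Cl]2 (4 mol %), (S)-5-(dinaphtho[2,1-d:1',2'-f][1,3,2]dioxaphosphepin-4-yl)-5H-dibenzo[b,f]azepine (16 mol %), KHF2, CF3CO2H, n-Bu4NBr (10 mol %), 1,4-dioxane, rt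
Reagents that add atoms: none
Why: Enantioconvergent iridium-catalysed allylic substitution, in which acid-assisted ionisation of either enantiomer of 3 gives one allyl complex of trivalent iridium held by the chiral phosphoramidite–olefin ligand and the alkynyl borate attacks its aryl-bearing terminus on the open face, so the branched 1,4-enyne with C7 (S) should form under catalyst control.

Step 4
Reactants: 6 methyl 3-(4-hydroxyphenyl)propanoate
Product: 7 methyl 3-[4-(methoxymethoxy)phenyl]propanoate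
Conditions: MOMCl, i-Pr2NEt, CH2Cl2, 0 °C → rt
Reagents that add atoms: chloromethyl methyl ether (MOMCl), COCCl
Why: Phenol O-alkylation to the MOM ether, as in step 1.

Step 5
Reactants: 7 methyl 3-[4-(methoxymethoxy)phenyl]propanoate
Product: 9 3-[4-(methoxymethoxy)phenyl]propanal, via diisobutylaluminium hemiacetal 8 (not isolated)
Conditions: i-Bu2AlH (1.05 equiv), CH2Cl2, −78 °C; MeOH, then aq. KNaC4H4O6 (potassium sodium tartrate)
Reagents that add atoms: none
Why: Partial ester reduction with i-Bu2AlH, in which the tetrahedral aluminium hemiacetal is stable at −78 °C and releases the aldehyde only on work-up.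

Step 6
Reactants: 9 3-[4-(methoxymethoxy)phenyl]propanal
Product: 11 (3S)-1-[4-(methoxymethoxy)phenyl]hex-5-en-3-ol, via diisopinocampheylborinate 10 (not isolated)
Conditions: (+)-Ipc2BOMe [(−)-α-pinene series], CH2=CHCH2MgBr, Et2O, −78 °C → rt; 9, −78 °C; then 3 M NaOH, 30% H2O2, 0 °C → rt
Reagents that add atoms: allylmagnesium bromide, C=CC[Mg]Br
Why: Brown allylation through a closed six-membered chair transition state with the aldehyde chain equatorial; the isopinocampheyl groups of the (−)-α-pinene series deliver the allyl group to the Re face of 9, which should set C3 as (S).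

Step 7
Reactants: 11 (3S)-1-[4-(methoxymethoxy)phenyl]hex-5-en-3-ol
Product: 12 tert-butyl{[(3S)-1-[4-(methoxymethoxy)phenyl]hex-5-en-3-yl]oxy}dimethylsilane
Conditions: TBSCl, imidazole, DMF, rt
Reagents that add atoms: tert-butyldimethylsilyl chloride, CC(C)(C)[Si](C)(C)Cl
Why: Imidazole-promoted silylation of the secondary alcohol gives a silyl ether that survives base, fluoride at 0 °C and heat but falls in the final acid step.

Step 8
Reactants: 5 trimethyl[(3S)-3-[4-(methoxymethoxy)phenyl]pent-4-en-1-yn-1-yl]silane; 12 tert-butyl{[(3S)-1-[4-(methoxymethoxy)phenyl]hex-5-en-3-yl]oxy}dimethylsilane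
Product: 13 tert-butyl{[(3S,5E,7S)-1,7-bis[4-(methoxymethoxy)phenyl]-9-(trimethylsilyl)non-5-en-8-yn-3-yl]oxy}dimethylsilane
Conditions: 12 (2–3 equiv), second-generation Grubbs catalyst RuCl2(=CHPh)(H2IMes)(PCy3) (5 mol %), 1,4-benzoquinone (10 mol %), CH2Cl2, 40 °C
Reagents that add atoms: none
Why: Olefin cross-metathesis between the readily dimerising terminal olefin 12 and the hindered, non-dimerising vinyl group of 5 should give the (E)-alkene under thermodynamic control, with the silylated alkyne a poor partner for enyne metathesis and benzoquinone suppressing hydride-induced double-bond migration.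

Step 9
Reactants: 13 tert-butyl{[(3S,5E,7S)-1,7-bis[4-(methoxymethoxy)phenyl]-9-(trimethylsilyl)non-5-en-8-yn-3-yl]oxy}dimethylsilane
Product: 14 tert-butyl{[(3S,5E,7R)-1,7-bis[4-(methoxymethoxy)phenyl]non-5-en-8-yn-3-yl]oxy}dimethylsilane
Conditions: K2CO3 (0.2 equiv), MeOH–THF, 0 °C → rt
Reagents that add atoms: none
Why: Methanolysis of the alkynyl C–Si bond (protodesilylation) under catalytic carbonate, which is too weak a base to remove the C7 hydrogen; the descriptor at C7 becomes R only because ethynyl ranks below aryl.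

Step 10
Reactants: 14 tert-butyl{[(3S,5E,7R)-1,7-bis[4-(methoxymethoxy)phenyl]non-5-en-8-yn-3-yl]oxy}dimethylsilane
Product: 17 tert-butyl{[(3S,5E,7S)-1,7-bis[4-(methoxymethoxy)phenyl]-9-[(triisopropylsilyl)oxy]non-5-en-8-yn-3-yl]oxy}dimethylsilane, via lithium acetylide 15 (not isolated), via lithium ynolate 16 (not isolated)
Conditions: LiN(SiMe3)2 (2.0 equiv), THF, −78 °C; t-BuOOH (1.0 equiv, in decane), −78 → 0 °C; i-Pr3SiOTf, −78 → 0 °C; filtration through Et3N-deactivated silica
Reagents that add atoms: tert-butyl hydroperoxide, CC(C)(C)OO; triisopropylsilyl trifluoromethanesulfonate, CC(C)[Si](C(C)C)(C(C)C)OS(=O)(=O)C(F)(F)F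
Why: Oxidation of the lithium acetylide by the electrophilic oxygen of LiOOt-Bu gives the ynolate, which the bulky silyl triflate captures at oxygen (ynol silyl ether synthesis); the amide base is limited to the amount needed for the alkyne C–H and the hydroperoxide O–H so that C7–H is left alone.

Step 11
Reactants: 18 3-ethoxycyclobut-2-en-1-one
Product: 19 cyclobutane-1,3-dione
Conditions: 2 M aq. HCl, 0 °C → rt; concentrate and crystallise cold
Reagents that add atoms: water, O
Why: Acid hydrolysis of a vinylogous ester by conjugate addition of water and loss of ethanol.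

Step 12
Reactants: 19 cyclobutane-1,3-dione
Product: 20 3-methoxycyclobut-2-en-1-one
Conditions: Me3SiCHN2, toluene–MeOH (4:1), 0 °C
Reagents that add atoms: (trimethylsilyl)diazomethane, C[Si](C)(C)C=[N+]=[N-]
Why: O-Methylation of the strongly acidic enol form of the 1,3-dione by a diazomethane equivalent (protonation at the diazo carbon, then methyl transfer to the enolate oxygen).

Step 13
Reactants: 17 tert-butyl{[(3S,5E,7S)-1,7-bis[4-(methoxymethoxy)phenyl]-9-[(triisopropylsilyl)oxy]non-5-en-8-yn-3-yl]oxy}dimethylsilane; 20 3-methoxycyclobut-2-en-1-one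
Product: 25 2-Hp-5-methoxy-3-[(triisopropylsilyl)oxy]phenol, via methoxy vinylketene 21 (not isolated), via vinylcyclobutenone adduct 22 (not isolated), via dienylketene 23 (not isolated), via cyclohexadienone 24 (not isolated)
Conditions: 20 (1.5 equiv), toluene (0.5 M), 110 °C, sealed tube
Reagents that add atoms: none
Why: Heating opens 20 by 4π electrocyclic ring opening to vinylketene 21, whose ketene C=C undergoes [2+2] cycloaddition with the ynol ether, the alkyne carbon C8 that carries C7 bonding to the ketene carbonyl carbon (bond C8–C13) and the oxygen-bearing alkyne carbon C9 to the ketene α-carbon (bond C9–C10) to give 22, which opens again to dienylketene 23. Ring A then closes by a thermal disrotatory 6π electrocyclisation that forms the C12–C13 bond, and dienone 24 tautomerises to phenol 25. The closest known reaction type is the Danheiser benzannulation of cyclobutenones with siloxyalkynes. No stereocentre is created, and the neutral thermal conditions should leave the doubly benzylic, allylic C7–H and the alkene geometry untouched. The one selectivity needed is the regiochemistry of the [2+2] step, which is secured by the polarisation of the ynol ether (its β-carbon C8 is the nucleophile) against the electrophilic ketene carbonyl carbon, so C7 ends between the two oxygens and para to the methoxy group. Because 20 is a vinylogous ester its ring opening is expected to be slower than that of 3-alkylcyclobutenones, hence 110 °C and a modest excess of 20.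

Step 14
Reactants: 25 2-Hp-5-methoxy-3-[(triisopropylsilyl)oxy]phenol
Product: 26 2-Hp-5-methoxybenzene-1,3-diol
Conditions: n-Bu4NF (1.05 equiv), THF, 0 °C, short reaction time; pH 7 buffer
Reagents that add atoms: none
Why: Fluoride-induced Si–O cleavage, in which phenoxide is a far better leaving group than a secondary alkoxide, so one equivalent at 0 °C should remove only the aryl silyl group and leave the C3 silyl ether.

Step 15
Reactants: 26 2-Hp-5-methoxybenzene-1,3-diol
Product: 27 2-Hp-5-methoxy-1,3-bis(methoxymethoxy)benzene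
Conditions: MOMCl (4 equiv), i-Pr2NEt (6 equiv), n-Bu4NI (cat.), CH2Cl2, 0 → 40 °C
Reagents that add atoms: chloromethyl methyl ether (MOMCl), COCCl
Why: Double phenol O-alkylation to MOM ethers, which mask the acidic protons before the organolithium step and later help to hold the aryllithium by chelation.

Step 16
Reactants: 27 2-Hp-5-methoxy-1,3-bis(methoxymethoxy)benzene
Product: 28 4-bromo-2-Hp-5-methoxy-1,3-bis(methoxymethoxy)benzene
Conditions: NBS (1.0 equiv), CH2Cl2, −78 → −20 °C, dark
Reagents that add atoms: N-bromosuccinimide, O=C1CCC(=O)N1Br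
Why: Electrophilic aromatic bromination of the most electron-rich ring; C10 and C12 each lie ortho to two oxygens and para to the third and are interchanged by rotation about the C7–C8 bond, so one equivalent at low temperature should give a single monobromide and leave the alkene and the mono-oxygenated rings alone.

Step 17
Reactants: 2 4-(methoxymethoxy)benzaldehyde; 29 diethyl {2-[methoxy(methyl)amino]-2-oxoethyl}phosphonate
Product: 30 (2E)-N-methoxy-3-[4-(methoxymethoxy)phenyl]-N-methylprop-2-enamide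
Conditions: NaH, THF, 0 °C → rt
Reagents that add atoms: none
Why: Horner–Wadsworth–Emmons olefination with a stabilised phosphonate anion, which should give the (E)-enamide.

Step 18
Reactants: 28 4-bromo-2-Hp-5-methoxy-1,3-bis(methoxymethoxy)benzene; 30 (2E)-N-methoxy-3-[4-(methoxymethoxy)phenyl]-N-methylprop-2-enamide
Product: 33 (2E)-1-[3-Hp-6-methoxy-2,4-bis(methoxymethoxy)phenyl]-3-[4-(methoxymethoxy)phenyl]prop-2-en-1-one, via aryllithium 31 (not isolated), via lithium hemiaminal adduct 32 (not isolated)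
Conditions: t-BuLi (2.1 equiv), THF, −78 °C; 30 (1.5 equiv), −78 → −40 °C; then H2O/NH4Cl
Reagents that add atoms: none
Why: Bromine–lithium exchange, faster at −78 °C than any deprotonation, gives the aryllithium, which adds 1,2 to the amide carbonyl (Weinreb ketone synthesis); the chelated tetrahedral adduct persists until work-up and so prevents over-addition.

Step 19
Reactants: 33 (2E)-1-[3-Hp-6-methoxy-2,4-bis(methoxymethoxy)phenyl]-3-[4-(methoxymethoxy)phenyl]prop-2-en-1-one
Product: 34 calyxin B, (2E)-1-{2,4-dihydroxy-3-[(1S,2E,5S)-5-hydroxy-1,7-bis(4-hydroxyphenyl)hept-2-en-1-yl]-6-methoxyphenyl}-3-(4-hydroxyphenyl)prop-2-en-1-one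
Conditions: HCl in MeOH (1.25 M)–THF, 0 °C → rt
Reagents that add atoms: none
Why: Acid-catalysed cleavage of the five aryl MOM acetals and solvolysis of the secondary silyl ether in methanolic HCl; the 2'-hydroxy-6'-methoxychalcone is held open by its hydrogen bond to the carbonyl and should not close to the flavanone at room temperature.

Compound list
1 | 4-hydroxybenzaldehyde | O=Cc1ccc(O)cc1 | starting material
2 | 4-(methoxymethoxy)benzaldehyde | COCOc1ccc(C=O)cc1 | intermediate
3 | rac-1-[4-(methoxymethoxy)phenyl]prop-2-en-1-ol | C=CC(O)c1ccc(OCOC)cc1 | intermediate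
4 | potassium trifluoro[(trimethylsilyl)ethynyl]borate | C[Si](C)(C)C#C[B-](F)(F)F.[K+] | starting material
5 | trimethyl[(3S)-3-[4-(methoxymethoxy)phenyl]pent-4-en-1-yn-1-yl]silane | C[Si](C)(C)C#C[C@@H](C=C)c1ccc(OCOC)cc1 | intermediate
6 | methyl 3-(4-hydroxyphenyl)propanoate | COC(=O)CCc1ccc(O)cc1 | starting material
7 | methyl 3-[4-(methoxymethoxy)phenyl]propanoate | COCOc1ccc(CCC(=O)OC)cc1 | intermediate
8 | diisobutylaluminium hemiacetal of 7 | COCOc1ccc(CCC(OC)O[Al](CC(C)C)CC(C)C)cc1 | intermediate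
9 | 3-[4-(methoxymethoxy)phenyl]propanal | COCOc1ccc(CCC=O)cc1 | intermediate
10 | (3S)-1-[4-(methoxymethoxy)phenyl]hex-5-en-3-yl diisopinocampheylborinate | C=CC[C@H](CCc1ccc(OCOC)cc1)OB([C@H]1C[C@H]2C[C@@H]([C@@H]1C)C2(C)C)[C@H]1C[C@H]2C[C@@H]([C@@H]1C)C2(C)C | intermediate
11 | (3S)-1-[4-(methoxymethoxy)phenyl]hex-5-en-3-ol | C=CC[C@@H](O)CCc1ccc(OCOC)cc1 | intermediate
12 | tert-butyl{[(3S)-1-[4-(methoxymethoxy)phenyl]hex-5-en-3-yl]oxy}dimethylsilane | C=CC[C@@H](O[Si](C)(C)C(C)(C)C)CCc1ccc(OCOC)cc1 | intermediate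
13 | tert-butyl{[(3S,5E,7S)-1,7-bis[4-(methoxymethoxy)phenyl]-9-(trimethylsilyl)non-5-en-8-yn-3-yl]oxy}dimethylsilane | C[Si](C)(C)C#C[C@@H](/C=C/C[C@@H](O[Si](C)(C)C(C)(C)C)CCc1ccc(OCOC)cc1)c1ccc(OCOC)cc1 | intermediate
14 | tert-butyl{[(3S,5E,7R)-1,7-bis[4-(methoxymethoxy)phenyl]non-5-en-8-yn-3-yl]oxy}dimethylsilane | C#C[C@@H](/C=C/C[C@@H](O[Si](C)(C)C(C)(C)C)CCc1ccc(OCOC)cc1)c1ccc(OCOC)cc1 | intermediate
15 | lithium acetylide of 14 | [Li]C#C[C@@H](/C=C/C[C@@H](O[Si](C)(C)C(C)(C)C)CCc1ccc(OCOC)cc1)c1ccc(OCOC)cc1 | intermediate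
16 | lithium ynolate from 15 | [Li]OC#C[C@@H](/C=C/C[C@@H](O[Si](C)(C)C(C)(C)C)CCc1ccc(OCOC)cc1)c1ccc(OCOC)cc1 | intermediate
17 | tert-butyl{[(3S,5E,7S)-1,7-bis[4-(methoxymethoxy)phenyl]-9-[(triisopropylsilyl)oxy]non-5-en-8-yn-3-yl]oxy}dimethylsilane | CC(C)[Si](C(C)C)(C(C)C)OC#C[C@@H](/C=C/C[C@@H](O[Si](C)(C)C(C)(C)C)CCc1ccc(OCOC)cc1)c1ccc(OCOC)cc1 | intermediate
18 | 3-ethoxycyclobut-2-en-1-one | CCOC1=CC(=O)C1 | starting material
19 | cyclobutane-1,3-dione | O=C1CC(=O)C1 | intermediate
20 | 3-methoxycyclobut-2-en-1-one | COC1=CC(=O)C1 | intermediate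
21 | 3-methoxybuta-1,3-dien-1-one | COC(=C)C=C=O | intermediate
22 | 2-Hp-4-(1-methoxyethenyl)-3-[(triisopropylsilyl)oxy]cyclobut-2-en-1-one | COC(=C)C1C(=O)C([C@@H](/C=C/C[C@@H](O[Si](C)(C)C(C)(C)C)CCc2ccc(OCOC)cc2)c2ccc(OCOC)cc2)=C1O[Si](C(C)C)(C(C)C)C(C)C | intermediate
23 | (3E)-2-Hp-5-methoxy-3-[(triisopropylsilyl)oxy]hexa-1,3,5-trien-1-one | COC(=C)/C=C(O[Si](C(C)C)(C(C)C)C(C)C)\C(=C=O)[C@@H](/C=C/C[C@@H](O[Si](C)(C)C(C)(C)C)CCc1ccc(OCOC)cc1)c1ccc(OCOC)cc1 | intermediate
24 | 2-Hp-5-methoxy-3-[(triisopropylsilyl)oxy]cyclohexa-2,4-dien-1-one | COC1=CC(O[Si](C(C)C)(C(C)C)C(C)C)=C([C@@H](/C=C/C[C@@H](O[Si](C)(C)C(C)(C)C)CCc2ccc(OCOC)cc2)c2ccc(OCOC)cc2)C(=O)C1 | intermediate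
25 | 2-Hp-5-methoxy-3-[(triisopropylsilyl)oxy]phenol | COc1cc(O)c([C@@H](/C=C/C[C@@H](O[Si](C)(C)C(C)(C)C)CCc2ccc(OCOC)cc2)c2ccc(OCOC)cc2)c(O[Si](C(C)C)(C(C)C)C(C)C)c1 | intermediate
26 | 2-Hp-5-methoxybenzene-1,3-diol | COc1cc(O)c([C@@H](/C=C/C[C@@H](O[Si](C)(C)C(C)(C)C)CCc2ccc(OCOC)cc2)c2ccc(OCOC)cc2)c(O)c1 | intermediate
27 | 2-Hp-5-methoxy-1,3-bis(methoxymethoxy)benzene | COCOc1cc(OC)cc(OCOC)c1[C@@H](/C=C/C[C@@H](O[Si](C)(C)C(C)(C)C)CCc1ccc(OCOC)cc1)c1ccc(OCOC)cc1 | intermediate
28 | 4-bromo-2-Hp-5-methoxy-1,3-bis(methoxymethoxy)benzene | COCOc1cc(OC)c(Br)c(OCOC)c1[C@@H](/C=C/C[C@@H](O[Si](C)(C)C(C)(C)C)CCc1ccc(OCOC)cc1)c1ccc(OCOC)cc1 | intermediate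
29 | diethyl {2-[methoxy(methyl)amino]-2-oxoethyl}phosphonate | CCOP(=O)(CC(=O)N(C)OC)OCC | starting material
30 | (2E)-N-methoxy-3-[4-(methoxymethoxy)phenyl]-N-methylprop-2-enamide | CON(C)C(=O)/C=C/c1ccc(OCOC)cc1 | intermediate
31 | [3-Hp-6-methoxy-2,4-bis(methoxymethoxy)phenyl]lithium | COCOc1cc(OC)c([Li])c(OCOC)c1[C@@H](/C=C/C[C@@H](O[Si](C)(C)C(C)(C)C)CCc1ccc(OCOC)cc1)c1ccc(OCOC)cc1 | intermediate
32 | lithium hemiaminal adduct of 31 and 30 | COCOc1cc(OC)c(C(O[Li])(N(C)OC)/C=C/c2ccc(OCOC)cc2)c(OCOC)c1[C@@H](/C=C/C[C@@H](O[Si](C)(C)C(C)(C)C)CCc1ccc(OCOC)cc1)c1ccc(OCOC)cc1 | intermediate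
33 | (2E)-1-[3-Hp-6-methoxy-2,4-bis(methoxymethoxy)phenyl]-3-[4-(methoxymethoxy)phenyl]prop-2-en-1-one | COCOc1cc(OC)c(C(=O)/C=C/c2ccc(OCOC)cc2)c(OCOC)c1[C@@H](/C=C/C[C@@H](O[Si](C)(C)C(C)(C)C)CCc1ccc(OCOC)cc1)c1ccc(OCOC)cc1 | intermediate
34 | calyxin B | COc1cc(O)c([C@@H](/C=C/C[C@@H](O)CCc2ccc(O)cc2)c2ccc(O)cc2)c(O)c1C(=O)/C=C/c1ccc(O)cc1 | target

Total step count: 19.
Longest linear sequence: 13 steps (steps 4, 5, 6, 7, 8, 9, 10, 13, 14, 15, 16, 18, 19).

Steps most likely to fail

Step 13. The vinylogous ester resonance of 20 may slow the first electrocyclic opening so much that, at the temperature needed, the ynol ether is lost by silyl migration to a silylketene, or the new phenol is acylated by excess ketene. The fallback sets out from 17 and generates the same vinylketene 21 at room temperature by 1,4-dehydrochlorination instead of ring opening. Commercial methyl (2E)-3-methoxybut-2-enoate is saponified (LiOH, THF–H2O) to (2E)-3-methoxybut-2-enoic acid F1, which is converted with (COCl)2 and catalytic DMF into (2E)-3-methoxybut-2-enoyl chloride F2. Slow addition of F2 to 17 and Et3N in CH2Cl2 at 0 °C → rt should give 21 and, by [2+2] cycloaddition, the adduct 22. Warming 22 in toluene at 80 °C then takes it through 23 and 24 to 25, where the route is rejoined.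

Step 18. Addition of the di-ortho-substituted aryllithium to the amide carbonyl may be slow, and base-induced loss of the N-methoxy group of 30 or proton transfer from C7–H may then overtake it. The fallback sets out from 28 and uses an aldehyde as the more reactive electrophile. Aldehyde 2 is homologated with Ph3P=CHCHO (toluene, 80 °C, Wittig reaction) to (2E)-3-[4-(methoxymethoxy)phenyl]prop-2-enal F3. Aryllithium 31, made from 28 as before, is added to F3 at −78 °C to give (2E)-1-[3-Hp-6-methoxy-2,4-bis(methoxymethoxy)phenyl]-3-[4-(methoxymethoxy)phenyl]prop-2-en-1-ol F4. F4 is taken on without chromatography and oxidised with MnO2 in CH2Cl2 at rt to 33, where the route is rejoined.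

Step 8. Turnover at the branched allylic olefin may be low, the alkyne may bind the ruthenium carbene, and the double bond may migrate into conjugation with ring B, which would erase C7. The fallback sets out from 5 and moves the metathesis behind the ring construction, where the alkyne has become ring A. K2CO3 in MeOH gives 1-(methoxymethoxy)-4-[(3R)-pent-1-en-4-yn-3-yl]benzene F5. The conditions of step 10 convert F5 through its lithium acetylide F6 and lithium ynolate F7 into the triisopropylsilyl ynol ether F8. Heating F8 with 20 as in step 13 should proceed through cyclobutenone adduct F9, dienylketene F10 and cyclohexadienone F11 to 5-methoxy-2-[(1S)-1-[4-(methoxymethoxy)phenyl]prop-2-en-1-yl]-3-[(triisopropylsilyl)oxy]phenol F12. F12 is a 3,3-diarylpropene, a substrate type that is well behaved in cross-metathesis. With 12 and the second-generation Grubbs catalyst RuCl2(=CHPh)(H2IMes)(PCy3) in CH2Cl2 at 40 °C it should give 25, where the route is rejoined.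

Further compounds
F1 | step 13 | (2E)-3-methoxybut-2-enoic acid | CO/C(C)=C/C(=O)O
F2 | step 13 | (2E)-3-methoxybut-2-enoyl chloride | CO/C(C)=C/C(=O)Cl
F3 | step 18 | (2E)-3-[4-(methoxymethoxy)phenyl]prop-2-enal | O=C/C=C/c1ccc(OCOC)cc1
F4 | step 18 | (2E)-1-[3-Hp-6-methoxy-2,4-bis(methoxymethoxy)phenyl]-3-[4-(methoxymethoxy)phenyl]prop-2-en-1-ol | COCOc1cc(OC)c(C(O)/C=C/c2ccc(OCOC)cc2)c(OCOC)c1[C@@H](/C=C/C[C@@H](O[Si](C)(C)C(C)(C)C)CCc1ccc(OCOC)cc1)c1ccc(OCOC)cc1
F5 | step 8 | 1-(methoxymethoxy)-4-[(3R)-pent-1-en-4-yn-3-yl]benzene | C#C[C@@H](C=C)c1ccc(OCOC)cc1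
F6 | step 8 | lithium acetylide of F5 | [Li]C#C[C@@H](C=C)c1ccc(OCOC)cc1
F7 | step 8 | lithium ynolate from F6 | [Li]OC#C[C@@H](C=C)c1ccc(OCOC)cc1
F8 | step 8 | triisopropyl{[(3S)-3-[4-(methoxymethoxy)phenyl]pent-4-en-1-yn-1-yl]oxy}silane | CC(C)[Si](C(C)C)(C(C)C)OC#C[C@@H](C=C)c1ccc(OCOC)cc1
F9 | step 8 | 4-(1-methoxyethenyl)-2-[(1S)-1-[4-(methoxymethoxy)phenyl]prop-2-en-1-yl]-3-[(triisopropylsilyl)oxy]cyclobut-2-en-1-one | COC(=C)C1C(=O)C([C@@H](C=C)c2ccc(OCOC)cc2)=C1O[Si](C(C)C)(C(C)C)C(C)C
F10 | step 8 | (3E)-5-methoxy-2-[(1S)-1-[4-(methoxymethoxy)phenyl]prop-2-en-1-yl]-3-[(triisopropylsilyl)oxy]hexa-1,3,5-trien-1-one | COC(=C)/C=C(O[Si](C(C)C)(C(C)C)C(C)C)\C(=C=O)[C@@H](C=C)c1ccc(OCOC)cc1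
F11 | step 8 | 5-methoxy-2-[(1S)-1-[4-(methoxymethoxy)phenyl]prop-2-en-1-yl]-3-[(triisopropylsilyl)oxy]cyclohexa-2,4-dien-1-one | COC1=CC(O[Si](C(C)C)(C(C)C)C(C)C)=C([C@@H](C=C)c2ccc(OCOC)cc2)C(=O)C1
F12 | step 8 | 5-methoxy-2-[(1S)-1-[4-(methoxymethoxy)phenyl]prop-2-en-1-yl]-3-[(triisopropylsilyl)oxy]phenol | COc1cc(O)c([C@@H](C=C)c2ccc(OCOC)cc2)c(O[Si](C(C)C)(C(C)C)C(C)C)c1
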